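**Plan**

- The 3-alkoxypyridine is treated as a ring-expanded furan. N1, the thiazolyl-bearing C6 and the oxygen on C5 correspond to the amine nitrogen, the aminomethine carbon and the ring oxygen of a 2-furylmethylamine. Pyridine C5, C4, C3 and C2 are the four furan carbons, with the C4 methoxy and C2 carboxyl already in place as a 4-methoxyfuran-2-carboxylate.
- Retrosynthetic cuts: the C5 O–methyl bond and the ester; then N1–C2 (pyridine to furan); then the aminomethine–furan C–C bond (furyl-magnesium plus thiazole-4-carbaldehyde N-sulfinyl imine); then thiazole C2–CH2 (B-alkyl Suzuki); then the chain C4'–C5' bond (epoxide opening).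
- Forward order: side chain, then attachment to the bought thiazole, then aldehyde and imine, then union with the furan, then N-Boc, then anodic ring expansion, then O-methylation, then saponification. The pyridine is the only ring that is built.
- Stereochemistry: the single (S)-carbinol comes from (S)-propylene oxide, whose C–O bond is never broken. The aminomethine centre is made without control and disappears on aromatisation.

Key step: step 9

Remarks on the chemistry (assumptions):
- Compounds 1, 4 (as a THF solution) and 7 are taken as purchasable.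
- Racemic tert-butanesulfinamide is used, because the sulfur centre and the new aminomethine centre are both erased later. Compounds 12 and 14–18 are therefore stereoisomer mixtures at those positions, with the (S)-carbinol fixed.
- The silyl ether is removed on purpose together with the sulfinyl group in step 8, so the key-step precursor carries a free secondary alcohol.

**Route**

Step 1
Reactants: 1 methyl 4-bromofuran-2-carboxylate
Product: 2 methyl 4-methoxyfuran-2-carboxylate
Conditions: NaOMe (2 equiv, 25 wt% in MeOH), CuBr (10 mol%), dry MeOH/DMF, 90 °C, sealed vessel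
Reagents that add atoms: sodium methoxide, [Na+].[O-]C
Why: Ullmann-type copper-catalysed methoxylation of a heteroaryl bromide, in which the 2-ester activates the β-bromofuran and methoxide in dry methanol can only exchange the methyl ester degenerately.

Step 2
Reactants: 3 (S)-propylene oxide; 4 but-3-enylmagnesium bromide
Product: 5 (S)-hept-6-en-2-ol
Conditions: CuI (10 mol%), THF, −30 → 0 °C; aq NH4Cl
Reagents that add atoms: none
Why: Copper-catalysed Grignard opening of a terminal epoxide is an SN2 attack at the unsubstituted CH2, so the C–O stereocentre of 3 is carried over untouched as the (S)-alcohol.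

Step 3
Reactants: 5 (S)-hept-6-en-2-ol
Product: 6 (S)-tert-butyl(hept-6-en-2-yloxy)dimethylsilane
Conditions: TBSCl (1.2 equiv), imidazole (2 equiv), DMF, rt
Reagents that add atoms: tert-butyldimethylsilyl chloride, CC(C)(C)[Si](C)(C)Cl
Why: Standard silylation removes the acidic OH so that it consumes neither DIBAL-H in step 5 nor the furylmagnesium reagent in step 7.

Step 4
Reactants: 6 (S)-tert-butyl(hept-6-en-2-yloxy)dimethylsilane; 7 ethyl 2-bromothiazole-4-carboxylate
Product: 9 ethyl 2-[(6S)-6-(tert-butyldimethylsilyloxy)heptyl]-1,3-thiazole-4-carboxylate, via alkyl-9-BBN adduct 8 (not isolated)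
Conditions: 9-BBN (0.5 M in THF), 0 °C → rt; then 7, Pd(dppf)Cl2 (5 mol%), aq K3PO4, DMF/THF, 50 °C
Reagents that add atoms: none
Why: Anti-Markovnikov hydroboration followed by B-alkyl Suzuki–Miyaura coupling, where the C=N-activated 2-bromothiazole adds readily to Pd(0), dppf suppresses β-hydride elimination, and mild phosphate base should spare the ester and silyl ether.

Step 5
Reactants: 9 ethyl 2-[(6S)-6-(tert-butyldimethylsilyloxy)heptyl]-1,3-thiazole-4-carboxylate
Product: 10 2-[(6S)-6-(tert-butyldimethylsilyloxy)heptyl]-1,3-thiazole-4-carbaldehyde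
Conditions: DIBAL-H (1.1 equiv), CH2Cl2, −78 °C; MeOH, then aq Rochelle salt
Reagents that add atoms: none
Why: Partial DIBAL-H reduction of an ester stops at the aluminium hemiacetal at −78 °C (here also chelated by the thiazole nitrogen) and gives the aldehyde only on work-up, as is routine for thiazole-4-carboxylates.

Step 6
Reactants: 10 2-[(6S)-6-(tert-butyldimethylsilyloxy)heptyl]-1,3-thiazole-4-carbaldehyde; 11 tert-butanesulfinamide (racemic)
Product: 12 (E)-N-({2-[(6S)-6-(tert-butyldimethylsilyloxy)heptyl]-1,3-thiazol-4-yl}methylidene)-2-methylpropane-2-sulfinamide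
Conditions: Ti(OEt)4 (2 equiv), THF, rt; brine
Reagents that add atoms: none
Why: Ellman condensation, with Ti(OEt)4 as Lewis acid and water scavenger, gives an isolable, activated (E)-N-sulfinyl aldimine under neutral conditions that leave the silyl ether alone.

Step 7
Reactants: 2 methyl 4-methoxyfuran-2-carboxylate; 12 (E)-N-sulfinyl aldimine
Product: 14 methyl 5-{[(tert-butylsulfinyl)amino]{2-[(6S)-6-(tert-butyldimethylsilyloxy)heptyl]-1,3-thiazol-4-yl}methyl}-4-methoxyfuran-2-carboxylate (mixture at sulfur and at the aminomethine carbon), via furylmagnesium chloride 13 (not isolated)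
Conditions: 2 (1.3 equiv), TMPMgCl·LiCl (1.25 equiv), THF, −40 °C; then 12, −40 → 0 °C; aq NH4Cl
Reagents that add atoms: none
Why: Directed magnesiation with the Knochel–Hauser base at the most acidic furan C–H (C5, next to the ring oxygen and ortho to OMe) gives an ester-tolerant heteroaryl Grignard that adds 1,2 to the sulfinyl imine; the new centre forms as an epimer mixture, which does not matter because this carbon becomes aromatic C6.

Step 8
Reactants: 14 sulfinamide adduct
Product: 16 methyl 5-{[(tert-butoxycarbonyl)amino]{2-[(6S)-6-hydroxyheptyl]-1,3-thiazol-4-yl}methyl}-4-methoxyfuran-2-carboxylate (both aminomethine epimers), via amino alcohol hydrochloride 15 (not isolated)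
Conditions: HCl (4 M in dioxane, 5 equiv), MeOH, 0 °C → rt; concentrate; then Boc2O (1.2 equiv), Et3N (3 equiv), CH2Cl2, 0 °C → rt
Reagents that add atoms: di-tert-butyl dicarbonate, CC(C)(C)OC(=O)OC(=O)OC(C)(C)C
Why: Methanolic HCl removes the Ellman auxiliary and the silyl ether in one operation while the ammonium and the ester shield the methoxyfuran from protonation, and Boc2O without DMAP then acylates only nitrogen to give the carbamate needed for oxidative furan methoxylation.

Step 9
Reactants: 16 Boc-protected furylmethylamine
Product: 19 methyl 5-hydroxy-6-{2-[(6S)-6-hydroxyheptyl]-1,3-thiazol-4-yl}-4-methoxypyridine-2-carboxylate, via trimethoxydihydrofuran bis-ketal 17 (not isolated), via amino ene-dione hydrochloride 18 (not isolated)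
Conditions: NaBr (0.3 equiv), MeOH, undivided cell, graphite anode/Pt cathode, constant current, ca. 2.2 F/mol, −10 °C; then HCl (4 M in dioxane, to ca. 1.5 M) in the same pot, 0 → 40 °C; then aq NaHCO3 to pH 7
Reagents that add atoms: none
Why: Bromide-mediated anodic oxidation (Clauson-Kaas methoxylation, the electrochemical entry to the aza-Achmatowicz manifold) adds two methoxy groups from the solvent across the furan α-carbons to give bis-ketal 17 while hydrogen forms at the cathode. Methanolic HCl with adventitious water then ionises the ketals, opens the ring to the cis-ene-dione (or its methanol adducts) and cleaves the Boc group to give 18, in which the former furan oxygen is the ketone oxygen next to the aminomethine carbon. Nitrogen adds to the α-keto-ester carbonyl in a 6-exo-trig closure (the other electrophilic carbons would give three- or four-membered rings), dehydration forms the N1–C2 imine, and enolisation of the α-amino ketone aromatises the ring to the 3-pyridinol, completed on neutralisation. No stereocentre is created: the ketal centres and both aminomethine epimers converge on the planar pyridine, and the remote (S)-carbinol is untouched. The step needs oxidation of the furan in preference to the thiazole and the secondary alcohol, which the 4-methoxy donor should secure by making the furan the most electron-rich π-system toward electrogenerated bromine at low temperature and limited charge; it also needs the enol-ether methoxy to survive, which the nearly anhydrous methanolic acid secures because exchange at that carbon is degenerate. The closest known reaction type is the electrolytic methoxylation of N-acyl furfurylamines and their acid rearrangement to 3-hydroxypyridines, applied here to a furan that also carries a 2-ester, a 4-methoxy group and a thiazole.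

Step 10
Reactants: 19 pyridinol
Product: 20 methyl 6-{2-[(6S)-6-hydroxyheptyl]-1,3-thiazol-4-yl}-4,5-dimethoxypyridine-2-carboxylate
Conditions: MeI (1.2 equiv), K2CO3 (1.5 equiv), DMF, rt
Reagents that add atoms: iodomethane, CI
Why: Williamson O-methylation of the acidic pyridinol under carbonate, which does not deprotonate the aliphatic alcohol, while the ring nitrogen is flanked by the ester and the thiazolyl group and is therefore a poor site for N-methylation.

Step 11
Reactants: 20 dimethoxy picolinate methyl ester
Product: 21 6-{2-[(6S)-6-hydroxyheptyl]-1,3-thiazol-4-yl}-4,5-dimethoxypyridine-2-carboxylic acid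
Conditions: LiOH·H2O (2 equiv), THF/H2O 3:1, rt; then 1 M HCl to pH 3–4
Reagents that add atoms: lithium hydroxide, [Li+].[OH-]
Why: Saponification of the activated picolinate ester by acyl–oxygen cleavage at room temperature touches neither the aryl methyl ethers nor the carbinol stereocentre.

**Compound list**

1 | methyl 4-bromofuran-2-carboxylate | COC(=O)c1cc(Br)co1 | starting material
2 | methyl 4-methoxyfuran-2-carboxylate | COC(=O)c1cc(OC)co1 | intermediate
3 | (S)-propylene oxide | C[C@H]1CO1 | starting material
4 | but-3-enylmagnesium bromide | C=CCC[Mg]Br | starting material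
5 | (S)-hept-6-en-2-ol | C=CCCC[C@H](C)O | intermediate
6 | (S)-tert-butyl(hept-6-en-2-yloxy)dimethylsilane | C=CCCC[C@H](C)O[Si](C)(C)C(C)(C)C | intermediate
7 | ethyl 2-bromothiazole-4-carboxylate | CCOC(=O)c1csc(Br)n1 | starting material
8 | 9-[(6S)-6-(tert-butyldimethylsilyloxy)heptyl]-9-borabicyclo[3.3.1]nonane (not isolated) | B1(CCCCC[C@H](C)O[Si](C)(C)C(C)(C)C)C2CCCC1CCC2 | intermediate
9 | ethyl 2-[(6S)-6-(tert-butyldimethylsilyloxy)heptyl]-1,3-thiazole-4-carboxylate | CCOC(=O)c1csc(CCCCC[C@H](C)O[Si](C)(C)C(C)(C)C)n1 | intermediate
10 | 2-[(6S)-6-(tert-butyldimethylsilyloxy)heptyl]-1,3-thiazole-4-carbaldehyde | O=Cc1csc(CCCCC[C@H](C)O[Si](C)(C)C(C)(C)C)n1 | intermediate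
11 | tert-butanesulfinamide (racemic) | CC(C)(C)S(N)=O | starting material
12 | (E)-N-({2-[(6S)-6-(tert-butyldimethylsilyloxy)heptyl]-1,3-thiazol-4-yl}methylidene)-2-methylpropane-2-sulfinamide (racemic at sulfur) | CC(C)(C)S(=O)/N=C/c1csc(CCCCC[C@H](C)O[Si](C)(C)C(C)(C)C)n1 | intermediate
13 | [3-methoxy-5-(methoxycarbonyl)furan-2-yl]magnesium chloride, LiCl complex (not isolated) | COC(=O)c1cc(OC)c([Mg]Cl)o1 | intermediate
14 | methyl 5-{[(tert-butylsulfinyl)amino]{2-[(6S)-6-(tert-butyldimethylsilyloxy)heptyl]-1,3-thiazol-4-yl}methyl}-4-methoxyfuran-2-carboxylate (mixture at sulfur and aminomethine carbon) | COC(=O)c1cc(OC)c(C(NS(=O)C(C)(C)C)c2csc(CCCCC[C@H](C)O[Si](C)(C)C(C)(C)C)n2)o1 | intermediate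
15 | methyl 5-(amino{2-[(6S)-6-hydroxyheptyl]-1,3-thiazol-4-yl}methyl)-4-methoxyfuran-2-carboxylate hydrochloride (both epimers, not isolated) | COC(=O)c1cc(OC)c(C(N)c2csc(CCCCC[C@H](C)O)n2)o1.Cl | intermediate
16 | methyl 5-{[(tert-butoxycarbonyl)amino]{2-[(6S)-6-hydroxyheptyl]-1,3-thiazol-4-yl}methyl}-4-methoxyfuran-2-carboxylate (both epimers) | COC(=O)c1cc(OC)c(C(NC(=O)OC(C)(C)C)c2csc(CCCCC[C@H](C)O)n2)o1 | intermediate
17 | methyl 5-{[(tert-butoxycarbonyl)amino]{2-[(6S)-6-hydroxyheptyl]-1,3-thiazol-4-yl}methyl}-2,4,5-trimethoxy-2,5-dihydrofuran-2-carboxylate (diastereomer mixture, not isolated) | COC(=O)C1(OC)C=C(OC)C(OC)(C(NC(=O)OC(C)(C)C)c2csc(CCCCC[C@H](C)O)n2)O1 | intermediate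
18 | methyl 6-amino-6-{2-[(6S)-6-hydroxyheptyl]-1,3-thiazol-4-yl}-4-methoxy-2,5-dioxohex-3-enoate hydrochloride, the two ketone carbons cis across C3=C4 (not isolated) | COC(=O)C(=O)/C=C(OC)\C(=O)C(N)c1csc(CCCCC[C@H](C)O)n1.Cl | intermediate
19 | methyl 5-hydroxy-6-{2-[(6S)-6-hydroxyheptyl]-1,3-thiazol-4-yl}-4-methoxypyridine-2-carboxylate | COC(=O)c1cc(OC)c(O)c(-c2csc(CCCCC[C@H](C)O)n2)n1 | intermediate
20 | methyl 6-{2-[(6S)-6-hydroxyheptyl]-1,3-thiazol-4-yl}-4,5-dimethoxypyridine-2-carboxylate | COC(=O)c1cc(OC)c(OC)c(-c2csc(CCCCC[C@H](C)O)n2)n1 | intermediate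
21 | 6-{2-[(6S)-6-hydroxyheptyl]-1,3-thiazol-4-yl}-4,5-dimethoxypyridine-2-carboxylic acid | COc1cc(C(=O)O)nc(-c2csc(CCCCC[C@H](C)O)n2)c1OC | target

**Step count**

Total: 11 steps. Longest linear sequence: 10 steps (3 → 21 through steps 2–11); the furan branch (step 1) joins at step 7.

**Steps most likely to fail**

1. Step 9. Electrogenerated bromine may attack the thiazole C5–H or oxidise the carbinol. The enol-ether methoxy may be lost by hydrolysis during ketal opening. The amino ene-dione may isomerise to the trans form or condense intermolecularly before ring closure. Fallback: starting from 16, the oxidation and the aromatisation are separated. NBS with NaHCO3/NaOAc in THF/H2O at 0 °C should give the aza-Achmatowicz hemiaminal methyl 1-(tert-butoxycarbonyl)-2-hydroxy-6-{2-[(6S)-6-hydroxyheptyl]-1,3-thiazol-4-yl}-4-methoxy-5-oxo-1,2,5,6-tetrahydropyridine-2-carboxylate F1, which already contains the N1–C2 bond and can be purified. TFA in CH2Cl2 then removes the Boc group and dehydrates the ring, returning to the route at 19.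

2. Step 7. The amide base may deprotonate C3 (between ester and methoxy) instead of C5, or the base or the furylmagnesium may attack the ester before the imine is added. Fallback: starting from 2, bromination with NBS in MeCN at 0 °C at the enol-ether-activated α-position should give methyl 5-bromo-4-methoxyfuran-2-carboxylate F2. Bromine–magnesium exchange with i-PrMgCl·LiCl in THF at −40 °C then generates the metal at a fixed position without any amide base and returns to the route at 13.

3. Step 1. Methoxide or traces of hydroxide may cleave the ester at 90 °C, the bromide may be reduced off, or the copper-mediated C–O coupling on the β-bromofuran may stall. Fallback: starting from 1, Miyaura borylation (B2pin2, Pd(dppf)Cl2, KOAc, dioxane, 90 °C) should give methyl 4-(4,4,5,5-tetramethyl-1,3,2-dioxaborolan-2-yl)furan-2-carboxylate F3. Oxidation with NaBO3·4H2O in THF/H2O gives methyl 4-hydroxyfuran-2-carboxylate F4 (in equilibrium with its furan-3(2H)-one tautomer), and O-methylation with Me2SO4/K2CO3 in acetone returns to the route at 2.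

**Further compounds**

F1 | step 9 | methyl 1-(tert-butoxycarbonyl)-2-hydroxy-6-{2-[(6S)-6-hydroxyheptyl]-1,3-thiazol-4-yl}-4-methoxy-5-oxo-1,2,5,6-tetrahydropyridine-2-carboxylate | COC(=O)C1(O)C=C(OC)C(=O)C(c2csc(CCCCC[C@H](C)O)n2)N1C(=O)OC(C)(C)C
F2 | step 7 | methyl 5-bromo-4-methoxyfuran-2-carboxylate | COC(=O)c1cc(OC)c(Br)o1
F3 | step 1 | methyl 4-(4,4,5,5-tetramethyl-1,3,2-dioxaborolan-2-yl)furan-2-carboxylate | COC(=O)c1cc(B2OC(C)(C)C(C)(C)O2)co1
F4 | step 1 | methyl 4-hydroxyfuran-2-carboxylate | COC(=O)c1cc(O)co1
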